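**Strategy**

The seven-membered ring (C2–C8) and the five-membered ring (C5, C6, C9–C11) share the C5–C6 bond, C4 carries oxygen between C3 and C5, and C8 carries oxygen inside the C6–C7–C8–C2 unit. Cutting C2–C3 and C5–C6 therefore gives an oxyallyl cation (C3–C4–C5) tethered through C9–C11 to a 2-silyloxydiene. One intramolecular (4+3) cycloaddition builds both rings, the quaternary C6 and two differentiated carbonyls (C4 free, C8 masked). The precursor is an acyclic chloromethyl ketone carrying a (Z)-TIPS dienol ether; its C9/C11 syn-diol is locked as a p-methoxybenzylidene acetal so that the diene can only close with the C6 methyl cis to O9.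

Key step: step 11

Numbering used throughout: C8 = ring ketone carbon; C2 = methyl-bearing alkene carbon; C3 = alkene CH; C4 = carbinol carbon bearing the ester; C5 = ring-fusion CH; C6 = quaternary methyl carbon; C7 = CH2; C9 = secondary carbinol; C10 = CH2; C11 = isopropyl carbinol; O4, O9, O11 are the oxygens on these carbons.

Remark: (−)-Ipc2BCl is assigned as the reagent that delivers the 9R carbinol by analogy with related methyl ketone–enal aldols; if the opposite sense is found, (+)-Ipc2BCl is used and nothing else changes.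

Remark: C8 in 14 and C2 in 20–28 arise as epimer mixtures that converge later; their SMILES leave these centres open.

Remark: acid 27 is taken as a purchasable reagent.

**Route**

Step 1
Reactants: 1 prop-2-yn-1-ol
Product: 3 (E)-3-iodo-2-methylprop-2-en-1-ol, via alkenylalane 2 (not isolated)
Conditions: Me3Al (3 equiv), Cp2ZrCl2 (25 mol%), CH2Cl2, 0 °C → rt; then I2, THF, −30 → 0 °C
Reagents that add atoms: trimethylaluminium C[Al](C)C; iodine II
Why: Negishi zirconium-catalysed carboalumination adds methyl and aluminium syn across the alkyne (methyl to the internal carbon), and iodinolysis of the C–Al bond with retention fixes the E alkene that becomes C6=C7.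

Step 2
Reactants: 3 (E)-3-iodo-2-methylprop-2-en-1-ol
Product: 4 (E)-3-iodo-2-methylprop-2-enal
Conditions: MnO2, CH2Cl2, rt
Reagents that add atoms: none
Why: Manganese dioxide oxidises the allylic alcohol selectively to the enal without touching the vinyl iodide or the alkene geometry.

Step 3
Reactants: 5 3-methylbutan-2-one; 4 (E)-3-iodo-2-methylprop-2-enal
Product: 7 (5R,6E)-5-hydroxy-7-iodo-2,6-dimethylhept-6-en-3-one, via boron enolate 6 (not isolated)
Conditions: (−)-Ipc2BCl, Et3N, Et2O, 0 °C; then 4, −78 → −20 °C; then H2O2, MeOH, pH 7 buffer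
Reagents that add atoms: none
Why: Paterson boron aldol: the less substituted Ipc2B enolate adds to the aldehyde through a cyclic transition state in which the isopinocampheyl ligands select the aldehyde face, which should set C9 as R.

Step 4
Reactants: 7 (5R,6E)-5-hydroxy-7-iodo-2,6-dimethylhept-6-en-3-one; 8 bromoacetyl bromide
Product: 9 (1E,3R)-1-iodo-2,6-dimethyl-5-oxohept-1-en-3-yl bromoacetate
Conditions: pyridine, CH2Cl2, −20 → 0 °C
Reagents that add atoms: none
Why: O-acylation of the secondary alcohol by the acid bromide with a weak base at low temperature, which should avoid β-elimination of the β-acyloxy ketone.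

Step 5
Reactants: 9 (1E,3R)-1-iodo-2,6-dimethyl-5-oxohept-1-en-3-yl bromoacetate
Product: 11 (4S,6R)-4-hydroxy-6-[(E)-1-iodoprop-1-en-2-yl]-4-(propan-2-yl)oxan-2-one, via samarium enolate 10 (not isolated)
Conditions: SmI2 (2.2 equiv), THF, −78 °C; aq NH4Cl
Reagents that add atoms: none
Why: SmI2-mediated intramolecular Reformatsky reaction: the Sm(III) enolate adds to the C11 ketone through a chair-like chelate with the alkenyl and isopropyl groups equatorial and the samarium-bound oxygen axial, which sets C11 with O9 and O11 syn along the C5–C11–C10–C9–C6 chain; the vinyl iodide is inert to SmI2 without HMPA.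

Step 6
Reactants: 11 (4S,6R)-4-hydroxy-6-[(E)-1-iodoprop-1-en-2-yl]-4-(propan-2-yl)oxan-2-one
Product: 12 methyl 2-[(2S,4S,6R)-6-[(E)-1-iodoprop-1-en-2-yl]-2-(4-methoxyphenyl)-4-(propan-2-yl)-1,3-dioxan-4-yl]acetate
Conditions: 4-MeOC6H4CH(OMe)2 (3 equiv), MeOH (5 equiv), CSA (10 mol%), CH2Cl2, rt
Reagents that add atoms: 4-methoxybenzaldehyde dimethyl acetal COc1ccc(C(OC)OC)cc1; methanol CO
Why: Acid-catalysed methanolysis of the δ-lactone with in situ transacetalisation of the released syn-1,3-diol (the known lactone to alkylidene dihydroxy ester conversion); thermodynamic control places aryl, alkenyl and CH2CO2Me equatorial, which fixes the acetal carbon.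

Step 7
Reactants: 12 methyl 2-[(2S,4S,6R)-6-[(E)-1-iodoprop-1-en-2-yl]-2-(4-methoxyphenyl)-4-(propan-2-yl)-1,3-dioxan-4-yl]acetate; 13 propanal
Product: 14 methyl 2-[(2S,4S,6R)-6-[(E)-4-hydroxyhex-2-en-2-yl]-2-(4-methoxyphenyl)-4-(propan-2-yl)-1,3-dioxan-4-yl]acetate (C8 epimers)
Conditions: CrCl2 (4 equiv), NiCl2 (1 mol%), DMSO, rt
Reagents that add atoms: none
Why: Nozaki–Hiyama–Kishi coupling: the alkenylchromium(III) species forms with retention of the E geometry and adds only to the aldehyde, leaving ester and acetal untouched; the C8 configuration is irrelevant.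

Step 8
Reactants: 14 methyl 2-[(2S,4S,6R)-6-[(E)-4-hydroxyhex-2-en-2-yl]-2-(4-methoxyphenyl)-4-(propan-2-yl)-1,3-dioxan-4-yl]acetate
Product: 15 methyl 2-[(2S,4S,6R)-2-(4-methoxyphenyl)-6-[(E)-4-oxohex-2-en-2-yl]-4-(propan-2-yl)-1,3-dioxan-4-yl]acetate
Conditions: Dess–Martin periodinane, CH2Cl2, 0 °C → rt
Reagents that add atoms: none
Why: Dess–Martin oxidation of the allylic alcohol to the E enone under conditions that the acetal and ester tolerate.

Step 9
Reactants: 15 methyl 2-[(2S,4S,6R)-2-(4-methoxyphenyl)-6-[(E)-4-oxohex-2-en-2-yl]-4-(propan-2-yl)-1,3-dioxan-4-yl]acetate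
Product: 16 methyl 2-[(2S,4S,6R)-2-(4-methoxyphenyl)-4-(propan-2-yl)-6-[(2E,4Z)-4-(triisopropylsilyloxy)hexa-2,4-dien-2-yl]-1,3-dioxan-4-yl]acetate
Conditions: TIPSOTf, Et3N, CH2Cl2, −78 → 0 °C
Reagents that add atoms: triisopropylsilyl trifluoromethanesulfonate CC(C)[Si](OS(=O)(=O)C(F)(F)F)(C(C)C)C(C)C
Why: Soft enolisation of the ethyl ketone at its α′ CH2 gives the cross-conjugated 2-silyloxydiene with Z geometry (OSi cis to CH3); the ester is not enolised under these conditions.

Step 10
Reactants: 16 methyl 2-[(2S,4S,6R)-2-(4-methoxyphenyl)-4-(propan-2-yl)-6-[(2E,4Z)-4-(triisopropylsilyloxy)hexa-2,4-dien-2-yl]-1,3-dioxan-4-yl]acetate; 17 chloroiodomethane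
Product: 18 1-chloro-3-[(2S,4S,6R)-2-(4-methoxyphenyl)-4-(propan-2-yl)-6-[(2E,4Z)-4-(triisopropylsilyloxy)hexa-2,4-dien-2-yl]-1,3-dioxan-4-yl]propan-2-one (key-step precursor)
Conditions: MeLi·LiBr (added last), THF–Et2O, −78 °C; then AcOH, −78 °C
Reagents that add atoms: none
Why: Chloromethyllithium homologation of an ester: the carbenoid formed by I/Li exchange adds once to give a tetrahedral alkoxide that is stable at −78 °C and collapses to the chloromethyl ketone on acidic quench; the silyl dienol ether and the acetal are inert to organolithiums at this temperature.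

Step 11
Reactants: 18 1-chloro-3-[(2S,4S,6R)-2-(4-methoxyphenyl)-4-(propan-2-yl)-6-[(2E,4Z)-4-(triisopropylsilyloxy)hexa-2,4-dien-2-yl]-1,3-dioxan-4-yl]propan-2-one
Product: 20 cis-fused acetal cycloadduct (C4 ketone; C7=C8 TIPS enol ether; O9/O11 4-methoxybenzylidene acetal; H5 and 6-CH3 syn to O9/O11; C2 epimers), via oxyallyl cation 19 (not isolated)
Conditions: CF3CH2ONa (1.5 equiv), CF3CH2OH (0.01 M), −20 °C → rt
Reagents that add atoms: none
Why: Trifluoroethoxide enolises 18 toward C5 (bulky C11 cis to O−) and the allylic C3–Cl bond ionises in trifluoroethanol to the oxyallyl cation 19; the nucleophilic C2 terminus of the silyl enol ether bonds to C3 while the oxyallyl terminus C5 bonds to C6, concertedly but asynchronously or through a short-lived silyloxyallyl cation. The closest known reaction type is the intramolecular (4+3) cycloaddition of oxyallyl cations, made from α-halo ketones with base in fluorinated alcohols, with tethered dienes. The cyclopentane closes by union of the tethered termini C5 and C6 across C11–C10–C9 (5-exo-type closure onto the diene terminus), and the cycloheptenone closes as the 4π+2π periphery through the C2–C3 and C5–C6 bonds in a compact transition state. C6 is controlled by the acetal: for C5 to reach C6 both must stand axial on the dioxane, the O–CH(Ar)–O bridge then covers the O9/O11 face of the forming cyclopentane, so C7 and C4 can only lie on the opposite face, which puts the C6 methyl cis to O9 and gives the cis ring fusion at C5 (H5 syn to the methyl), corrected in step 14. The step needs this facial selectivity, which the locked syn-diol acetal secures, and an s-cis diene, which the E alkene at C6=C7 (tether outside) and the Z enol ether (C2 methyl outside) allow; regiochemistry is fixed by the tether.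

Step 12
Reactants: 20 cis-fused acetal cycloadduct
Product: 21 cis-fused 9,11-diol 4,8-dione (H5 syn to 6-CH3; C2 epimers)
Conditions: 2 N HCl, THF, rt
Reagents that add atoms: none
Why: Aqueous acid hydrolyses the p-methoxybenzylidene acetal (strained in the bicyclic array) and protonates the silyl enol ether at C7 to release the C8 ketone; the tertiary alcohol should survive dilute acid at room temperature.

Step 13
Reactants: 21 cis-fused 9,11-diol 4,8-dione
Product: 23 cis-fused 9-O-TBS 11-O-TMS 4,8-dione, via mono-TBS ether 22 (not isolated)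
Conditions: TBSOTf (1.1 equiv), 2,6-lutidine, CH2Cl2, −78 → −20 °C; then N-(trimethylsilyl)imidazole, rt
Reagents that add atoms: tert-butyldimethylsilyl trifluoromethanesulfonate CC(C)(C)[Si](C)(C)OS(=O)(=O)C(F)(F)F; N-(trimethylsilyl)imidazole C[Si](C)(C)n1ccnc1
Why: Silyl ether formation: the triflate at low temperature silylates only the secondary C9–OH, and N-TMS-imidazole then caps the hindered tertiary C11–OH under neutral conditions so that base cannot cause retro-aldol cleavage of the C5–C11 bond in the next step.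

Step 14
Reactants: 23 cis-fused 9-O-TBS 11-O-TMS 4,8-dione
Product: 25 trans-fused 9-O-TBS 11-hydroxy 4,8-dione (H5 anti to 6-CH3), via trans-fused TMS ether 24 (not isolated)
Conditions: DBU (20 mol%), toluene, 50 °C; then 1 N HCl, THF, 0 °C
Reagents that add atoms: none
Why: Base-mediated epimerisation through the C4 enolate: in the cis isomer C4 is eclipsed with the isopropyl group on C11 and crowded by C7, so equilibration should favour the trans-fused ketone; brief dilute acid then removes only the labile tertiary TMS ether.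

Step 15
Reactants: 25 trans-fused 9-O-TBS 11-hydroxy 4,8-dione
Product: 26 trans-fused 4,11-diol 8-ketone 9-O-TBS ether (O4 syn to H5)
Conditions: Me4NBH(OAc)3, MeCN–AcOH, −30 → 0 °C
Reagents that add atoms: none
Why: Evans–Saksena directed reduction: the borohydride binds O11 and delivers hydride intramolecularly to the C4 face syn to the C5–C11 bond, which sets C4 with O4 syn to H5 (the equatorial alcohol, anti to the C6 methyl); the C8 ketone has no neighbouring hydroxyl and is not reduced by this reagent.

Step 16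
Reactants: 26 trans-fused 4,11-diol 8-ketone 9-O-TBS ether; 27 4-[(tert-butyldimethylsilyl)oxy]benzoic acid
Product: 28 C4 4-(TBS-oxy)benzoate of 26 (C2 epimers)
Conditions: EDC·HCl, DMAP, CH2Cl2, rt
Reagents that add atoms: none
Why: Steglich esterification acylates the only secondary hydroxyl with retention at C4; the tertiary C11–OH does not react.

Step 17
Reactants: 28 C4 4-(TBS-oxy)benzoate
Product: 29 bis-TBS ether of the target (C2=C3 enone)
Conditions: IBX (2.5 equiv), DMSO–fluorobenzene, 70 °C
Reagents that add atoms: none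
Why: IBX dehydrogenation through the C8 enol: unsaturation can only develop toward C3 because C7 is flanked by the quaternary C6, and both C2 epimers give the same trisubstituted enone.

Step 18
Reactants: 29 bis-TBS ether of the target
Product: 30 target CNP0199397.1
Conditions: HF·pyridine, pyridine, THF, 0 °C → rt
Reagents that add atoms: none
Why: Fluoride-mediated desilylation removes the alkyl and the aryl TBS ethers under non-basic conditions that should leave the aryl ester, the γ-acyloxy enone and the tertiary alcohol untouched.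

**Compound list**

1 | prop-2-yn-1-ol | C#CCO | starting material
2 | (E)-alkenylalane: dimethylaluminium alkoxide of (E)-3-(dimethylalumanyl)-2-methylprop-2-en-1-ol | C[Al](C)OC/C(C)=C/[Al](C)C | intermediate
3 | (E)-3-iodo-2-methylprop-2-en-1-ol | OC/C(C)=C/I | intermediate
4 | (E)-3-iodo-2-methylprop-2-enal | O=C/C(C)=C/I | intermediate
5 | 3-methylbutan-2-one | CC(C)C(C)=O | starting material
6 | diisopinocampheylboron enolate of 3-methylbutan-2-one (less substituted enolate, from (−)-Ipc2BCl) | C=C(OB([C@@H]1C[C@@H]2C[C@H]([C@H]1C)C2(C)C)[C@@H]1C[C@@H]2C[C@H]([C@H]1C)C2(C)C)C(C)C | intermediate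
7 | (5R,6E)-5-hydroxy-7-iodo-2,6-dimethylhept-6-en-3-one | CC(C)C(=O)C[C@@H](O)/C(C)=C/I | intermediate
8 | bromoacetyl bromide | BrCC(Br)=O | starting material
9 | (1E,3R)-1-iodo-2,6-dimethyl-5-oxohept-1-en-3-yl bromoacetate | CC(C)C(=O)C[C@@H](OC(=O)CBr)/C(C)=C/I | intermediate
10 | samarium(III) enolate of the acetate ester of 7 | CC(C)C(=O)C[C@@H](OC(=C)O[Sm](I)I)/C(C)=C/I | intermediate
11 | (4S,6R)-4-hydroxy-6-[(E)-1-iodoprop-1-en-2-yl]-4-(propan-2-yl)oxan-2-one (OH trans to the alkenyl group) | O=C1C[C@](O)(C(C)C)C[C@H](/C(C)=C/I)O1 | intermediate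
12 | methyl 2-[(2S,4S,6R)-6-[(E)-1-iodoprop-1-en-2-yl]-2-(4-methoxyphenyl)-4-(propan-2-yl)-1,3-dioxan-4-yl]acetate (aryl, alkenyl and CH2CO2Me all cis) | COC(=O)C[C@]1(C(C)C)C[C@H](/C(C)=C/I)O[C@H](c2ccc(OC)cc2)O1 | intermediate
13 | propanal | CCC=O | starting material
14 | methyl 2-[(2S,4S,6R)-6-[(E)-4-hydroxyhex-2-en-2-yl]-2-(4-methoxyphenyl)-4-(propan-2-yl)-1,3-dioxan-4-yl]acetate (C8 epimers) | COC(=O)C[C@]1(C(C)C)C[C@H](/C(C)=C/C(O)CC)O[C@H](c2ccc(OC)cc2)O1 | intermediate
15 | methyl 2-[(2S,4S,6R)-2-(4-methoxyphenyl)-6-[(E)-4-oxohex-2-en-2-yl]-4-(propan-2-yl)-1,3-dioxan-4-yl]acetate | COC(=O)C[C@]1(C(C)C)C[C@H](/C(C)=C/C(=O)CC)O[C@H](c2ccc(OC)cc2)O1 | intermediate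
16 | methyl 2-[(2S,4S,6R)-2-(4-methoxyphenyl)-4-(propan-2-yl)-6-[(2E,4Z)-4-(triisopropylsilyloxy)hexa-2,4-dien-2-yl]-1,3-dioxan-4-yl]acetate | COC(=O)C[C@]1(C(C)C)C[C@H](/C(C)=C/C(O[Si](C(C)C)(C(C)C)C(C)C)=C/C)O[C@H](c2ccc(OC)cc2)O1 | intermediate
17 | chloroiodomethane | ClCI | starting material
18 | 1-chloro-3-[(2S,4S,6R)-2-(4-methoxyphenyl)-4-(propan-2-yl)-6-[(2E,4Z)-4-(triisopropylsilyloxy)hexa-2,4-dien-2-yl]-1,3-dioxan-4-yl]propan-2-one (key-step precursor) | ClCC(=O)C[C@]1(C(C)C)C[C@H](/C(C)=C/C(O[Si](C(C)C)(C(C)C)C(C)C)=C/C)O[C@H](c2ccc(OC)cc2)O1 | intermediate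
19 | oxyallyl cation (zwitterion) from 18, C3 cationic, C4–O−, C11 cis to O− | [CH2+]C(/[O-])=C/[C@]1(C(C)C)C[C@H](/C(C)=C/C(O[Si](C(C)C)(C(C)C)C(C)C)=C/C)O[C@H](c2ccc(OC)cc2)O1 | intermediate
20 | cis-fused cycloadduct: hydroazulene with C4 ketone, C7=C8 TIPS enol ether, C2-H/CH3 (epimers), 6-CH3 and H5 both syn to O9/O11, which are bridged by CH(4-MeOC6H4) | CC1CC(=O)[C@H]2[C@@](C)(C=C1O[Si](C(C)C)(C(C)C)C(C)C)[C@H]3C[C@]2(C(C)C)O[C@@H](c2ccc(OC)cc2)O3 | intermediate
21 | cis-fused 9,11-dihydroxy-4,8-dione (H5 syn to 6-CH3; O9, O11 and 6-CH3 on one face; C2 epimers) | CC1CC(=O)[C@H]2[C@@](C)(CC1=O)[C@H](O)C[C@@]2(O)C(C)C | intermediate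
22 | cis-fused 9-O-TBS 11-hydroxy-4,8-dione | CC1CC(=O)[C@H]2[C@@](C)(CC1=O)[C@H](O[Si](C)(C)C(C)(C)C)C[C@@]2(O)C(C)C | intermediate
23 | cis-fused 9-O-TBS 11-O-TMS 4,8-dione | CC1CC(=O)[C@H]2[C@@](C)(CC1=O)[C@H](O[Si](C)(C)C(C)(C)C)C[C@@]2(O[Si](C)(C)C)C(C)C | intermediate
24 | trans-fused 9-O-TBS 11-O-TMS 4,8-dione (H5 anti to 6-CH3) | CC1CC(=O)[C@@H]2[C@@](C)(CC1=O)[C@H](O[Si](C)(C)C(C)(C)C)C[C@@]2(O[Si](C)(C)C)C(C)C | intermediate
25 | trans-fused 9-O-TBS 11-hydroxy-4,8-dione | CC1CC(=O)[C@@H]2[C@@](C)(CC1=O)[C@H](O[Si](C)(C)C(C)(C)C)C[C@@]2(O)C(C)C | intermediate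
26 | trans-fused 4,11-dihydroxy-8-ketone 9-O-TBS ether (O4 syn to H5) | CC1C[C@H](O)[C@@H]2[C@@](C)(CC1=O)[C@H](O[Si](C)(C)C(C)(C)C)C[C@@]2(O)C(C)C | intermediate
27 | 4-[(tert-butyldimethylsilyl)oxy]benzoic acid | CC(C)(C)[Si](C)(C)Oc1ccc(C(=O)O)cc1 | starting material
28 | C4 4-[(tert-butyldimethylsilyl)oxy]benzoate of 26 (C2 epimers) | CC1C[C@H](OC(=O)c3ccc(O[Si](C)(C)C(C)(C)C)cc3)[C@@H]2[C@@](C)(CC1=O)[C@H](O[Si](C)(C)C(C)(C)C)C[C@@]2(O)C(C)C | intermediate
29 | bis-TBS ether of the target (C2=C3 enone; O9 and phenol silylated) | CC1=C[C@H](OC(=O)c3ccc(O[Si](C)(C)C(C)(C)C)cc3)[C@@H]2[C@@](C)(CC1=O)[C@H](O[Si](C)(C)C(C)(C)C)C[C@@]2(O)C(C)C | intermediate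
30 | CNP0199397.1 (4S,5S,6R,9R,11R in the numbering above) | CC1=C[C@H](OC(=O)c2ccc(O)cc2)[C@@H]2[C@@](C)(CC1=O)[C@H](O)C[C@@]2(O)C(C)C | target

**Step count and risks**

Total steps: 18. Longest linear sequence: 18 steps (1 → 30).

Steps most likely to fail:

1. Step 11. The primary chloride may be displaced at C3 by alkoxide or solvent faster than it ionises, the silyl dienol ether may be protodesilylated before the cation is trapped, or the strain of closing the acetal-bridged cyclopentane may slow the ring closure. The fallback uses a halogen-stabilised oxyallyl cation, which ionises more readily. It sets out from ester 16: dichloromethyllithium (CH2Cl2, LDA, THF, −78 °C) should give the dichloromethyl ketone F1. The same base and fluorinated-alcohol conditions should then give the 3-chloro cycloadduct F2 by the same (4+3) closure. Zinc–copper couple in NH4Cl/MeOH removes the C3 chlorine and the sequence comes back to the route at 20.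

2. Step 14. The equilibrium at C5 may not lie on the trans side while O11 carries a silyl group, or the C5 enolate may expel the β-silyloxy group. The fallback lets a metal chelate, not sterics, drive the equilibrium. It sets out from 21, which is silylated only at O9 and isolated as 22 (no new compound, F0). Treatment of 22 with MgBr2·OEt2 and Et3N in CH2Cl2 enolises the ketone softly while magnesium binds O11 and the C4 carbonyl, which is possible only when C4 is cis to O11, that is in the trans-fused isomer. Aqueous work-up should return the route at 25.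

3. Step 17. Dehydrogenation of the hindered C8 ketone may stall, overrun to a dienone, or cost the aryl silyl ether at 70 °C in DMSO. The fallback is a Saegusa–Ito sequence. It sets out from 28: TMSOTf and Et3N should give the more substituted C2=C8 trimethylsilyl enol ether, with O11 silylated as well, F3. Pd(OAc)2 in MeCN should give the C2=C3 enone still carrying the O11 TMS ether, F4. The conditions of step 18 remove this group together with the two TBS groups, so the fallback comes back to the route at 30.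

**Further compounds**

F1 | step 11 | 1,1-dichloro-3-[(2S,4S,6R)-2-(4-methoxyphenyl)-4-(propan-2-yl)-6-[(2E,4Z)-4-(triisopropylsilyloxy)hexa-2,4-dien-2-yl]-1,3-dioxan-4-yl]propan-2-one | ClC(Cl)C(=O)C[C@]1(C(C)C)C[C@H](/C(C)=C/C(O[Si](C(C)C)(C(C)C)C(C)C)=C/C)O[C@H](c2ccc(OC)cc2)O1
F2 | step 11 | 3-chloro analogue of cycloadduct 20 (C2 and C3 epimers) | CC1C(Cl)C(=O)[C@H]2[C@@](C)(C=C1O[Si](C(C)C)(C(C)C)C(C)C)[C@H]3C[C@]2(C(C)C)O[C@@H](c2ccc(OC)cc2)O3
F0 | step 14 | none | none
F3 | step 17 | C2=C8 trimethylsilyl enol ether of 28 with O11 as TMS ether | CC=1C[C@H](OC(=O)c3ccc(O[Si](C)(C)C(C)(C)C)cc3)[C@@H]2[C@@](C)(CC=1O[Si](C)(C)C)[C@H](O[Si](C)(C)C(C)(C)C)C[C@@]2(O[Si](C)(C)C)C(C)C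
F4 | step 17 | 11-O-TMS ether of 29 | CC1=C[C@H](OC(=O)c3ccc(O[Si](C)(C)C(C)(C)C)cc3)[C@@H]2[C@@](C)(CC1=O)[C@H](O[Si](C)(C)C(C)(C)C)C[C@@]2(O[Si](C)(C)C)C(C)C
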